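Nortopsentin A carries the same 6-bromoindol-3-yl ring on C2 and on C4 of its central imidazole ring. Both biaryl bonds (imidazole C2–indole C3 and imidazole C4–indole C3) are therefore disconnected together. One Suzuki–Miyaura operation joins two equivalents of a single N-tosyl-6-bromoindol-3-yl pinacol boronate to an N1-SEM imidazole bearing iodine at C2 and C4. This assembles the whole skeleton without closing a ring. The imidazole C–I bonds undergo oxidative addition far faster than the indole C6–Br bonds, so both bromines stay. SEM is then hydrolysed while the indoles are still sulfonylated, and hydroxide finally removes both tosyl groups.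

Key step: step 5

Assumption: the N–H tautomers of the 2,4(5)-disubstituted imidazole interconvert rapidly, so 14 and 15 are drawn only as the 1H-2,4-form. The target has no stereocentre.

Abbreviations: SEM = 2-(trimethylsilyl)ethoxymethyl, Ts = p-toluenesulfonyl, TMP = 2,2,6,6-tetramethylpiperidide, DME = 1,2-dimethoxyethane.

Step 1
Reactants: 1 4-iodo-1H-imidazole; 2 2-(trimethylsilyl)ethoxymethyl chloride (SEMCl)
Product: 3 4-iodo-1-SEM-imidazole
Conditions: NaH, THF, 0 °C; then 2, 0 °C → rt; minor 5-iodo isomer removed by chromatography
Reagents that add atoms: none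
Why: N-alkylation of the deprotonated imidazole by the chloromethyl ether should favour the nitrogen remote from the bulky, electron-withdrawing iodine, which makes the 1,4-isomer the main product.

Step 2
Reactants: 3 4-iodo-1-SEM-imidazole
Product: 5 2,4-diiodo-1-SEM-imidazole, via imidazol-2-ylmagnesium chloride 4 (not isolated)
Conditions: TMPMgCl·LiCl (1.2 equiv), THF, −20 °C; then transferred into I2 (1.4 equiv), THF, −20 °C → rt; aq Na2S2O3 work-up
Reagents that add atoms: iodine, [I][I]
Why: Directed deprotonative magnesiation with a hindered, non-nucleophilic amide removes the most acidic proton (C2–H, between the two nitrogens and next to the coordinating SEM oxygen) without the iodine–metal exchange at C4 that an alkyllithium would cause, and iodinolysis of the C–Mg bond installs the second iodine.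

Step 3
Reactants: 6 6-bromo-1H-indole
Product: 8 6-bromo-3-iodo-1-tosylindole, via 6-bromo-3-iodoindole 7 (not isolated)
Conditions: KOH (4 equiv), I2 (1.05 equiv), DMF, rt, dark; then TsCl (1.3 equiv), 0 °C → rt
Reagents that add atoms: iodine, [I][I]; p-toluenesulfonyl chloride, Cc1ccc(cc1)S(=O)(=O)Cl
Why: Electrophilic iodination under basic conditions goes to the nucleophilic indole C3, and N-sulfonylation in the same basic DMF solution avoids isolating the light- and acid-sensitive N–H 3-iodoindole.

Step 4
Reactants: 8 6-bromo-3-iodo-1-tosylindole; 9 2-isopropoxy-4,4,5,5-tetramethyl-1,3,2-dioxaborolane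
Product: 11 6-bromo-1-tosylindol-3-ylboronic acid pinacol ester, via indol-3-ylmagnesium chloride 10 (not isolated)
Conditions: i-PrMgCl (1.1 equiv), THF, −40 °C; then 9 (1.5 equiv), −40 °C → rt; aq NH4Cl
Reagents that add atoms: none
Why: Iodine–magnesium exchange is far faster at C3–I than at C6–Br at −40 °C, the N-sulfonylindol-3-yl Grignard reagent does not migrate to C2 as its lithium analogue does, and trapping with the borate ester gives the boronate without any palladium that could touch the bromide.

Step 5
Reactants: 5 2,4-diiodo-1-SEM-imidazole; 11 6-bromo-1-tosylindol-3-ylboronic acid pinacol ester (2.2 equiv)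
Product: 13 1-SEM-2,4-bis(6-bromo-1-tosylindol-3-yl)imidazole, via mono-coupled 4-iodoimidazole 12 (not isolated)
Conditions: Pd(PPh3)4 (8 mol %), 2 M aq Na2CO3, DME, degassed, 40 °C then 65 °C
Reagents that add atoms: none
Why: This is a Suzuki–Miyaura coupling run twice in one flask: zerovalent palladium inserts first into the C2–I bond, the more electron-poor one between N1 and N3, the carbonate-activated boronate hands its indol-3-yl group to palladium, reductive elimination gives mono-coupled iodide 12, and 12 passes through the same cycle at C4–I. The closest known reaction type is the cross-coupling of N-protected haloimidazoles with N-protected indol-3-ylboron reagents, including halogen-selective versions that spare a bromoindole. No ring is closed and no stereocentre is formed; the step makes only the two sp2–sp2 bonds imidazole C2–indole C3 and imidazole C4–indole C3. The selectivity needed is chemoselectivity for the two imidazole C–I bonds over the C6–Br bonds of 11, 12 and 13, and it is secured by the much faster oxidative addition of heteroaryl iodides to the PPh3-ligated catalyst at or below 65 °C, by only a slight excess of 11 and by stopping when 12 has gone. The order of reaction at C2 and C4 does not affect the outcome, since the same group enters both positions. The N-tosyl groups retard protodeboronation of 11, and the alcohol-free DME–water medium with a mild carbonate keeps them and the SEM group in place.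

Step 6
Reactants: 13 1-SEM-2,4-bis(6-bromo-1-tosylindol-3-yl)imidazole
Product: 14 2,4-bis(6-bromo-1-tosylindol-3-yl)-1H-imidazole
Conditions: 3 M aq HCl, EtOH/1,4-dioxane, 75 °C; neutralise with aq NaHCO3
Reagents that add atoms: none
Why: Acid-catalysed hydrolysis of the N,O-acetal is the standard SEM cleavage on imidazoles, and running it before detosylation means the formaldehyde released meets only sulfonyl-deactivated indoles, while N-tosyl groups and aryl bromides are stable to aqueous acid.

Step 7
Reactants: 14 2,4-bis(6-bromo-1-tosylindol-3-yl)-1H-imidazole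
Product: 15 nortopsentin A, 2,4-bis(6-bromo-1H-indol-3-yl)-1H-imidazole
Conditions: 2 M aq NaOH (excess), 1,4-dioxane, 70 °C; then aq NH4Cl to pH 8
Reagents that add atoms: none
Why: Hydroxide attacks sulfur of the N-sulfonylindoles (sulfonamide hydrolysis helped by the good indolide leaving group), the alcohol-free medium excludes any alkyl tosylate that could alkylate the imidazole, and the aryl bromides are inert.

Compound list
1 | 4-iodo-1H-imidazole | Ic1c[nH]cn1 | starting material
2 | 2-(trimethylsilyl)ethoxymethyl chloride | C[Si](C)(C)CCOCCl | starting material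
3 | 4-iodo-1-SEM-imidazole | C[Si](C)(C)CCOCn1cc(I)nc1 | intermediate
4 | (4-iodo-1-SEM-imidazol-2-yl)magnesium chloride (formed in situ) | C[Si](C)(C)CCOCn1cc(I)nc1[Mg]Cl | intermediate
5 | 2,4-diiodo-1-SEM-imidazole | C[Si](C)(C)CCOCn1cc(I)nc1I | intermediate
6 | 6-bromo-1H-indole | Brc1ccc2cc[nH]c2c1 | starting material
7 | 6-bromo-3-iodo-1H-indole (formed in situ) | Brc1ccc2c(I)c[nH]c2c1 | intermediate
8 | 6-bromo-3-iodo-1-tosylindole | Cc1ccc(cc1)S(=O)(=O)n1cc(I)c2ccc(Br)cc21 | intermediate
9 | 2-isopropoxy-4,4,5,5-tetramethyl-1,3,2-dioxaborolane | CC(C)OB1OC(C)(C)C(C)(C)O1 | starting material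
10 | (6-bromo-1-tosylindol-3-yl)magnesium chloride (formed in situ) | Cc1ccc(cc1)S(=O)(=O)n1cc([Mg]Cl)c2ccc(Br)cc21 | intermediate
11 | 6-bromo-1-tosylindol-3-ylboronic acid pinacol ester | CC1(C)OB(OC1(C)C)c1cn(S(=O)(=O)c2ccc(C)cc2)c2cc(Br)ccc12 | intermediate
12 | 2-(6-bromo-1-tosylindol-3-yl)-4-iodo-1-SEM-imidazole (formed in situ) | Cc1ccc(cc1)S(=O)(=O)n1cc(-c2nc(I)cn2COCC[Si](C)(C)C)c2ccc(Br)cc21 | intermediate
13 | 1-SEM-2,4-bis(6-bromo-1-tosylindol-3-yl)imidazole | Cc1ccc(cc1)S(=O)(=O)n1cc(-c2cn(COCC[Si](C)(C)C)c(-c3cn(S(=O)(=O)c4ccc(C)cc4)c4cc(Br)ccc34)n2)c2ccc(Br)cc21 | intermediate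
14 | 2,4-bis(6-bromo-1-tosylindol-3-yl)-1H-imidazole | Cc1ccc(cc1)S(=O)(=O)n1cc(-c2c[nH]c(-c3cn(S(=O)(=O)c4ccc(C)cc4)c4cc(Br)ccc34)n2)c2ccc(Br)cc21 | intermediate
15 | nortopsentin A | Brc1ccc2c(-c3c[nH]c(-c4c[nH]c5cc(Br)ccc45)n3)c[nH]c2c1 | target

Total step count: 7.

Longest linear sequence: 5 steps (steps 3, 4, 5, 6, 7 from 6; equally steps 1, 2, 5, 6, 7 from 1).

Steps most likely to fail

**Step 5.**
- What may go wrong: the second coupling at the more electron-rich C4–I bond lags and the boronate is consumed by protodeboronation in the aqueous base. Palladium then begins to insert into C6–Br bonds once iodide becomes scarce, which leads to chain growth.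
- Fallback: a base-free and water-free double Negishi coupling that sets out from 8 and 5. Iodide 8 is turned into Grignard reagent 10 with i-PrMgCl at −40 °C as in step 4. ZnCl2 in THF converts it into (6-bromo-1-tosylindol-3-yl)zinc chloride F1. About 2.3 equivalents of this reagent are coupled with 5 under Pd(PPh3)4 in THF at room temperature. The lower temperature widens the gap between iodide and bromide, and there is no boron group to lose.
- The fallback comes back to the route at 13.

**Step 2.**
- What may go wrong: competing deprotonation at C5 beside the iodine, or iodine transfer between metalated and iodinated imidazoles (halogen dance), so that the regiochemical integrity of the diiodide is lost.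
- Fallback: site-selective use of a triiodide, with no deprotonation, setting out from 1. Exhaustive iodination (I2, KI, aq NaOH) gives 2,4,5-triiodo-1H-imidazole F2. Its N-alkylation with 2 (NaH, THF) can give only one isomer, 2,4,5-triiodo-1-SEM-imidazole F3. One equivalent of 11 under the catalyst system of step 5 at room temperature to 40 °C should couple at the most reactive C2–I bond and give 2-(6-bromo-1-tosylindol-3-yl)-4,5-diiodo-1-SEM-imidazole F4. i-PrMgCl at −40 °C exchanges the C5 iodine next to N1 and gives [2-(6-bromo-1-tosylindol-3-yl)-4-iodo-1-SEM-imidazol-5-yl]magnesium chloride F5. An aq NH4Cl quench then delivers 12, which is isolated in this variant.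
- The fallback comes back to the route at 12, which takes up a second equivalent of 11 under the step 5 conditions to give 13.

**Step 1.**
- What may go wrong: poor discrimination between the two nitrogens of the ambident anion, so that material is lost to the wrong N-alkylation and the separation becomes laborious.
- Fallback: symmetrise first and remove one iodine afterwards, setting out from 1. Iodination with one equivalent of I2 (KI, aq NaOH) gives 4,5-diiodo-1H-imidazole F6, in which both nitrogens are equivalent. Alkylation with 2 (NaH, THF) therefore gives a single product, 4,5-diiodo-1-SEM-imidazole F7. i-PrMgCl (THF, −40 °C) selectively exchanges the C5 iodine adjacent to N1 and gives (4-iodo-1-SEM-imidazol-5-yl)magnesium chloride F8, which aq NH4Cl protonates.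
- The fallback comes back to the route at 3.

Further compounds
F1 | step 5 | (6-bromo-1-tosylindol-3-yl)zinc chloride | Cc1ccc(cc1)S(=O)(=O)n1cc([Zn]Cl)c2ccc(Br)cc21
F2 | step 2 | 2,4,5-triiodo-1H-imidazole | Ic1nc(I)c(I)[nH]1
F3 | step 2 | 2,4,5-triiodo-1-SEM-imidazole | C[Si](C)(C)CCOCn1c(I)nc(I)c1I
F4 | step 2 | 2-(6-bromo-1-tosylindol-3-yl)-4,5-diiodo-1-SEM-imidazole | Cc1ccc(cc1)S(=O)(=O)n1cc(-c2nc(I)c(I)n2COCC[Si](C)(C)C)c2ccc(Br)cc21
F5 | step 2 | [2-(6-bromo-1-tosylindol-3-yl)-4-iodo-1-SEM-imidazol-5-yl]magnesium chloride | Cc1ccc(cc1)S(=O)(=O)n1cc(-c2nc(I)c([Mg]Cl)n2COCC[Si](C)(C)C)c2ccc(Br)cc21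
F6 | step 1 | 4,5-diiodo-1H-imidazole | Ic1nc[nH]c1I
F7 | step 1 | 4,5-diiodo-1-SEM-imidazole | C[Si](C)(C)CCOCn1cnc(I)c1I
F8 | step 1 | (4-iodo-1-SEM-imidazol-5-yl)magnesium chloride | C[Si](C)(C)CCOCn1cnc(I)c1[Mg]Cl
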